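**Plan**

- Retrosynthetic cuts: the ring A C5–acyl bond (aryllithium plus cinnamoyl Weinreb amide), the two C–CH3 bonds of the carbinol (ester plus MeMgBr), the O1–C2 bond of the dihydrofuran (carbene O–H insertion) and the C3a–C3 bond (phloroglucinol plus acrylic acid).
- Enabling feature: C2 of the dihydrofuran ring bears O1 and the carbinol carbon. If that carbon is carried as an ester carbonyl, C2 is the carbon of an α-diazo ester lying three atoms (C3, C3a, C7a) from a free ortho phenol oxygen.
- Forward order: ring A comes from phloroglucinol; the three-carbon chain is attached as a dihydrocoumarin; diazo transfer and lactone methanolysis give the diazo phenol; the furan ring closes by copper carbene O–H insertion; carbinol formation, C5 acylation between the two MOM ethers and global deprotection follow.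
- Stereochemistry: the only stereocentre, C2 (S), is set in the ring closure by a chiral spiro-bisoxazoline copper catalyst and no later step touches it. The E alkene is bought with 4-hydroxycinnamic acid.

Key step: step 5

Assumption: the (Ra,R,R) ligand is taken to deliver the (2S) ester; should the first run show the opposite sense, the (Sa,S,S) ligand is used with no other change.

**Step 1**
Reactants: 1 phloroglucinol (used in excess); 2 acrylic acid
Product: 3 5,7-dihydroxychroman-2-one
Conditions: Amberlyst-15, toluene, reflux, Dean–Stark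
Reagents that add atoms: none
Why: Acid-catalysed Friedel–Crafts conjugate alkylation (hydroarylation) of acrylic acid by the very electron-rich arene followed by lactonisation onto the adjacent phenol should give the dihydrocoumarin, and the three equivalent ring positions leave no regiochemical choice.

**Step 2**
Reactants: 3 5,7-dihydroxychroman-2-one
Product: 4 5,7-bis(methoxymethoxy)chroman-2-one
Conditions: MOMCl, iPr2NEt, CH2Cl2, 0 °C to rt
Reagents that add atoms: chloromethyl methyl ether, COCCl
Why: O-alkylation of both phenols with MOMCl under a hindered amine base is a standard acetal protection that should leave the aryl lactone closed.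

**Step 3**
Reactants: 4 5,7-bis(methoxymethoxy)chroman-2-one
Product: 6 3-diazo-5,7-bis(methoxymethoxy)chroman-2-one, via 3-trifluoroacetyl lactone 5 (not isolated)
Conditions: LiN(SiMe3)2, THF, −78 °C; CF3CO2CH2CF3, −78 °C; aqueous work-up; then 4-O2NC6H4SO2N3, Et3N, H2O (1 equiv), MeCN, rt
Reagents that add atoms: 4-nitrobenzenesulfonyl azide, [N-]=[N+]=NS(=O)(=O)c1ccc(cc1)[N+](=O)[O-]; 2,2,2-trifluoroethyl trifluoroacetate, O=C(OCC(F)(F)F)C(F)(F)F (its atoms are carried only in 5)
Why: Danheiser detrifluoroacetylative diazo transfer: Claisen trifluoroacetylation of the lactone enolate at C3 gives 5, whose stabilised enolate should take up the diazo group from the sulfonyl azide with loss of the trifluoroacetyl unit as the N-sulfonyl amide.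

**Step 4**
Reactants: 6 3-diazo-5,7-bis(methoxymethoxy)chroman-2-one
Product: 7 methyl 2-diazo-3-[2-hydroxy-4,6-bis(methoxymethoxy)phenyl]propanoate
Conditions: NaOMe (1.1 equiv), MeOH–THF, 0 °C; then AcOH
Reagents that add atoms: sodium methoxide, C[O-].[Na+]
Why: Transesterification of the activated aryl ester by methoxide should open the lactone with the phenoxide as leaving group, the diazo ester being stable to alkoxide.

**Step 5**
Reactants: 7 methyl 2-diazo-3-[2-hydroxy-4,6-bis(methoxymethoxy)phenyl]propanoate
Product: 8 methyl (2S)-4,6-bis(methoxymethoxy)-2,3-dihydro-1-benzofuran-2-carboxylate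
Conditions: (CuOTf)2·C6H6 (2.5 mol %), (Ra,R,R)-7,7'-bis(4-phenyl-4,5-dihydrooxazol-2-yl)-1,1'-spirobiindane (6 mol %), NaB[3,5-(CF3)2C6H3]4 (6 mol %), 4 Å molecular sieves, CH2Cl2, 25 °C, slow addition of 7
Reagents that add atoms: none
Why: Monovalent copper, bound to the spiro-bisoxazoline and made cationic by the non-coordinating borate, should decompose the diazo ester with loss of N2 to an electrophilic copper carbene at the future C2; the ortho phenol oxygen attacks it to give a copper-associated oxonium ylide, and a 1,2-proton shift from oxygen to carbon completes the O–H insertion. The closest known reaction type is the copper/spiro-bisoxazoline-catalysed enantioselective intramolecular phenol O–H insertion of 2-diazo-3-(2-hydroxyaryl)propanoates to 2,3-dihydrobenzofuran-2-carboxylates. The five-membered ring closes by O1–C2 bond formation in a 5-exo sense, the Cu=C bond lying outside the new ring. The C2 stereocentre is set in the proton transfer, which takes place while the C2-symmetric ligand is still on copper, so the ligand pocket decides which face of C2 receives the proton. The step needs chemoselectivity for O–H insertion over 1,2-hydride shift from the benzylic CH2, over C–H insertion into the MOM groups and over intermolecular insertion; the adjacent phenol should capture the carbene faster than any of these, copper is less prone to hydride shift than Rh2(OAc)4-type catalysts, and slow addition suppresses the bimolecular path. Only one phenol is free, so no regiochemical question arises.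

**Step 6**
Reactants: 8 methyl (2S)-4,6-bis(methoxymethoxy)-2,3-dihydro-1-benzofuran-2-carboxylate; 9 methylmagnesium bromide
Product: 11 2-[(2S)-4,6-bis(methoxymethoxy)-2,3-dihydro-1-benzofuran-2-yl]propan-2-ol, via methyl ketone 10 (not isolated)
Conditions: MeMgBr (3.5 equiv), anhydrous CeCl3, THF, −78 to 0 °C; aqueous NH4Cl
Reagents that add atoms: none
Why: Double Grignard addition to the ester through ketone 10 should give the tertiary alcohol, and the weakly basic organocerium-type reagent suppresses enolisation at C2 so that the configuration is kept.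

**Step 7**
Reactants: 11 2-[(2S)-4,6-bis(methoxymethoxy)-2,3-dihydro-1-benzofuran-2-yl]propan-2-ol
Product: 12 {2-[(2S)-4,6-bis(methoxymethoxy)-2,3-dihydro-1-benzofuran-2-yl]propan-2-yl}oxy(triethyl)silane
Conditions: TESOTf, 2,6-lutidine, CH2Cl2, −78 °C
Reagents that add atoms: triethylsilyl trifluoromethanesulfonate, CC[Si](CC)(CC)OS(=O)(=O)C(F)(F)F
Why: Silyl triflate silylation of the tertiary alcohol is fast at −78 °C, where the aryl MOM acetals are not yet activated, and it removes an alkoxide that could otherwise steer the later metalation towards C7.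

**Step 8**
Reactants: 13 4-hydroxycinnamic acid
Product: 14 (E)-3-(4-hydroxyphenyl)-N-methoxy-N-methylprop-2-enamide
Conditions: MeNHOMe·HCl, EDC·HCl, HOBt, iPr2NEt, DMF, 0 °C to rt
Reagents that add atoms: N,O-dimethylhydroxylamine hydrochloride, CNOC.Cl
Why: Carbodiimide/HOBt amide coupling of hydroxycinnamic acids with amines tolerates the free phenol and should give the Weinreb amide with the E alkene unchanged.

**Step 9**
Reactants: 14 (E)-3-(4-hydroxyphenyl)-N-methoxy-N-methylprop-2-enamide
Product: 15 (E)-N-methoxy-3-[4-(methoxymethoxy)phenyl]-N-methylprop-2-enamide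
Conditions: MOMCl, iPr2NEt, CH2Cl2, 0 °C to rt
Reagents that add atoms: chloromethyl methyl ether, COCCl
Why: Standard MOM protection of the ring B phenol removes the only acidic proton of the acylating partner.

**Step 10**
Reactants: 12 {2-[(2S)-4,6-bis(methoxymethoxy)-2,3-dihydro-1-benzofuran-2-yl]propan-2-yl}oxy(triethyl)silane; 15 (E)-N-methoxy-3-[4-(methoxymethoxy)phenyl]-N-methylprop-2-enamide
Product: 18 (E)-1-[(2S)-4,6-bis(methoxymethoxy)-2-{2-[(triethylsilyl)oxy]propan-2-yl}-2,3-dihydro-1-benzofuran-5-yl]-3-[4-(methoxymethoxy)phenyl]prop-2-en-1-one, via aryllithium 16 (not isolated), via lithium hemiaminal alkoxide 17 (not isolated)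
Conditions: n-BuLi (1.15 equiv), TMEDA, THF, 0 °C; then 15, −78 to 0 °C; aqueous NH4Cl
Reagents that add atoms: n-butyllithium, [Li]CCCC (lithium is carried only in 16 and 17)
Why: Directed ortho-metalation should occur at C5, the one ring position flanked by two chelating MOM ethers, and the aryllithium then adds 1,2 to the Weinreb amide to give a chelated tetrahedral adduct that releases the enone only on work-up (Weinreb ketone synthesis).

**Step 11**
Reactants: 18 (E)-1-[(2S)-4,6-bis(methoxymethoxy)-2-{2-[(triethylsilyl)oxy]propan-2-yl}-2,3-dihydro-1-benzofuran-5-yl]-3-[4-(methoxymethoxy)phenyl]prop-2-en-1-one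
Product: 19 (E)-1-[(2S)-4,6-dihydroxy-2-(2-hydroxypropan-2-yl)-2,3-dihydro-1-benzofuran-5-yl]-3-(4-hydroxyphenyl)prop-2-en-1-one (CNP0254021.1)
Conditions: HCl (1.25 M in MeOH), MeOH, 0 °C to rt (to 40 °C if needed), stopped at full conversion
Reagents that add atoms: none
Why: Acid-catalysed acetal methanolysis should remove the three phenolic MOM groups and solvolyse the silyl ether in one operation, under conditions mild enough to leave the tertiary alcohol and the C2 stereocentre untouched.

**Compound list**

1 | phloroglucinol | Oc1cc(O)cc(O)c1 | starting material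
2 | acrylic acid | C=CC(=O)O | starting material
3 | 5,7-dihydroxychroman-2-one | O=C1CCc2c(O)cc(O)cc2O1 | intermediate
4 | 5,7-bis(methoxymethoxy)chroman-2-one | O=C1CCc2c(OCOC)cc(OCOC)cc2O1 | intermediate
5 | 5,7-bis(methoxymethoxy)-3-(trifluoroacetyl)chroman-2-one (racemic, largely enolised) | O=C1Oc2cc(OCOC)cc(OCOC)c2CC1C(=O)C(F)(F)F | intermediate
6 | 3-diazo-5,7-bis(methoxymethoxy)chroman-2-one | O=C1Oc2cc(OCOC)cc(OCOC)c2CC1=[N+]=[N-] | intermediate
7 | methyl 2-diazo-3-[2-hydroxy-4,6-bis(methoxymethoxy)phenyl]propanoate | COC(=O)C(=[N+]=[N-])Cc1c(O)cc(OCOC)cc1OCOC | intermediate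
8 | methyl (2S)-4,6-bis(methoxymethoxy)-2,3-dihydro-1-benzofuran-2-carboxylate | COC(=O)[C@@H]1Cc2c(OCOC)cc(OCOC)cc2O1 | intermediate
9 | methylmagnesium bromide | C[Mg]Br | starting material
10 | 1-[(2S)-4,6-bis(methoxymethoxy)-2,3-dihydro-1-benzofuran-2-yl]ethan-1-one | CC(=O)[C@@H]1Cc2c(OCOC)cc(OCOC)cc2O1 | intermediate
11 | 2-[(2S)-4,6-bis(methoxymethoxy)-2,3-dihydro-1-benzofuran-2-yl]propan-2-ol | CC(C)(O)[C@@H]1Cc2c(OCOC)cc(OCOC)cc2O1 | intermediate
12 | {2-[(2S)-4,6-bis(methoxymethoxy)-2,3-dihydro-1-benzofuran-2-yl]propan-2-yl}oxy(triethyl)silane | CC[Si](CC)(CC)OC(C)(C)[C@@H]1Cc2c(OCOC)cc(OCOC)cc2O1 | intermediate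
13 | 4-hydroxycinnamic acid, (E) | O=C(O)/C=C/c1ccc(O)cc1 | starting material
14 | (E)-3-(4-hydroxyphenyl)-N-methoxy-N-methylprop-2-enamide | CON(C)C(=O)/C=C/c1ccc(O)cc1 | intermediate
15 | (E)-N-methoxy-3-[4-(methoxymethoxy)phenyl]-N-methylprop-2-enamide | CON(C)C(=O)/C=C/c1ccc(OCOC)cc1 | intermediate
16 | [(2S)-4,6-bis(methoxymethoxy)-2-{2-[(triethylsilyl)oxy]propan-2-yl}-2,3-dihydro-1-benzofuran-5-yl]lithium | CC[Si](CC)(CC)OC(C)(C)[C@@H]1Cc2c(OCOC)c([Li])c(OCOC)cc2O1 | intermediate
17 | lithium alkoxide of the N-methoxy-N-methyl hemiaminal formed from 16 and 15 (mixture at the new carbinol carbon) | CC[Si](CC)(CC)OC(C)(C)[C@@H]1Cc2c(OCOC)c(C(O[Li])(/C=C/c3ccc(OCOC)cc3)N(C)OC)c(OCOC)cc2O1 | intermediate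
18 | (E)-1-[(2S)-4,6-bis(methoxymethoxy)-2-{2-[(triethylsilyl)oxy]propan-2-yl}-2,3-dihydro-1-benzofuran-5-yl]-3-[4-(methoxymethoxy)phenyl]prop-2-en-1-one | CC[Si](CC)(CC)OC(C)(C)[C@@H]1Cc2c(OCOC)c(C(=O)/C=C/c3ccc(OCOC)cc3)c(OCOC)cc2O1 | intermediate
19 | (E)-1-[(2S)-4,6-dihydroxy-2-(2-hydroxypropan-2-yl)-2,3-dihydro-1-benzofuran-5-yl]-3-(4-hydroxyphenyl)prop-2-en-1-one | CC(C)(O)[C@@H]1Cc2c(cc(O)c(C(=O)/C=C/c3ccc(O)cc3)c2O)O1 | target

**Step count**

Total: 11 steps. Longest linear sequence: 9 steps (steps 1 to 7, 10 and 11, from phloroglucinol); the amide fragment takes 2 steps (8 and 9).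

**Steps most likely to fail**

Step 3. The lithium enolate of the aryl lactone may fragment to a ketene and phenoxide, or the lactone may be opened by water and amine during the diazo transfer, so that material is lost before the diazo group is in place. The fallback sets out from 4 and returns at 7; it places the diazo group on an open-chain methyl ester whose phenol is masked. Methoxide opening of 4 (NaOMe, MeOH, 0 °C) should give methyl 3-[2-hydroxy-4,6-bis(methoxymethoxy)phenyl]propanoate F1, and TBSCl with imidazole in DMF its silyl ether, methyl 3-[2-(tert-butyldimethylsilyloxy)-4,6-bis(methoxymethoxy)phenyl]propanoate F2. Trifluoroacetylation of the ester enolate (LiN(SiMe3)2, CF3CO2CH2CF3, THF, −78 °C) gives the crude trifluoroacetyl ester F3, which with 4-nitrobenzenesulfonyl azide and Et3N in MeCN should give methyl 3-[2-(tert-butyldimethylsilyloxy)-4,6-bis(methoxymethoxy)phenyl]-2-diazopropanoate F4. Bu4NF buffered with AcOH in THF at 0 °C then frees the phenol to give 7.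

Step 10. The crowded aryllithium may be captured poorly by the conjugated amide (conjugate addition, or deprotonation of the N-methoxy group with breakdown of the amide), and metalation may partly stray to C7 or to the benzylic C3. The fallback sets out from 15 and 12 and returns at 18; it replaces the amide by a non-enolisable, far more electrophilic aldehyde and moves the oxidation to the end. DIBAL-H reduction of 15 (THF, −78 °C) should give (E)-3-[4-(methoxymethoxy)phenyl]prop-2-enal F5. Aryllithium 16, made from 12 as in step 10, adds to it at −78 °C to give the allylic benzylic alcohol (E)-1-[(2S)-4,6-bis(methoxymethoxy)-2-{2-[(triethylsilyl)oxy]propan-2-yl}-2,3-dihydro-1-benzofuran-5-yl]-3-[4-(methoxymethoxy)phenyl]prop-2-en-1-ol F6 as a mixture at the carbinol carbon. MnO2 in CH2Cl2 oxidises this doubly activated alcohol to 18.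

Step 11. The freed 2',6'-dihydroxychalcone may undergo acid-promoted oxa-Michael closure to the isomeric flavanone, or the tertiary alcohol may ionise, during the time needed to cleave the last MOM group. The fallback sets out from 12 and returns at 19; it removes the protecting groups before the enone exists and forms the enone last in strong base, where the chalcone phenolate resists ring closure. Aryllithium 16 (from 12 as in step 10) is quenched with N-methoxy-N-methylacetamide to give the acetophenone 1-[(2S)-4,6-bis(methoxymethoxy)-2-{2-[(triethylsilyl)oxy]propan-2-yl}-2,3-dihydro-1-benzofuran-5-yl]ethan-1-one F7. Methanolic HCl then gives 1-[(2S)-4,6-dihydroxy-2-(2-hydroxypropan-2-yl)-2,3-dihydro-1-benzofuran-5-yl]ethan-1-one F8. Claisen–Schmidt condensation of F8 with 4-hydroxybenzaldehyde (concentrated aqueous KOH, EtOH, rt), followed by cold acidification, should give 19.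

**Further compounds**

F1 | step 3 | methyl 3-[2-hydroxy-4,6-bis(methoxymethoxy)phenyl]propanoate | COC(=O)CCc1c(O)cc(OCOC)cc1OCOC
F2 | step 3 | methyl 3-[2-(tert-butyldimethylsilyloxy)-4,6-bis(methoxymethoxy)phenyl]propanoate | COC(=O)CCc1c(O[Si](C)(C)C(C)(C)C)cc(OCOC)cc1OCOC
F3 | step 3 | methyl 2-{[2-(tert-butyldimethylsilyloxy)-4,6-bis(methoxymethoxy)phenyl]methyl}-4,4,4-trifluoro-3-oxobutanoate | COC(=O)C(Cc1c(O[Si](C)(C)C(C)(C)C)cc(OCOC)cc1OCOC)C(=O)C(F)(F)F
F4 | step 3 | methyl 3-[2-(tert-butyldimethylsilyloxy)-4,6-bis(methoxymethoxy)phenyl]-2-diazopropanoate | COC(=O)C(=[N+]=[N-])Cc1c(O[Si](C)(C)C(C)(C)C)cc(OCOC)cc1OCOC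
F5 | step 10 | (E)-3-[4-(methoxymethoxy)phenyl]prop-2-enal | COCOc1ccc(/C=C/C=O)cc1
F6 | step 10 | (E)-1-[(2S)-4,6-bis(methoxymethoxy)-2-{2-[(triethylsilyl)oxy]propan-2-yl}-2,3-dihydro-1-benzofuran-5-yl]-3-[4-(methoxymethoxy)phenyl]prop-2-en-1-ol | CC[Si](CC)(CC)OC(C)(C)[C@@H]1Cc2c(OCOC)c(C(O)/C=C/c3ccc(OCOC)cc3)c(OCOC)cc2O1
F7 | step 11 | 1-[(2S)-4,6-bis(methoxymethoxy)-2-{2-[(triethylsilyl)oxy]propan-2-yl}-2,3-dihydro-1-benzofuran-5-yl]ethan-1-one | CC[Si](CC)(CC)OC(C)(C)[C@@H]1Cc2c(OCOC)c(C(C)=O)c(OCOC)cc2O1
F8 | step 11 | 1-[(2S)-4,6-dihydroxy-2-(2-hydroxypropan-2-yl)-2,3-dihydro-1-benzofuran-5-yl]ethan-1-one | CC(C)(O)[C@@H]1Cc2c(O)c(C(C)=O)c(O)cc2O1
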